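## The problem

The target 24 is an 18-membered bis(bibenzyl) cyclophane built from four six-membered rings, two diaryl ether oxygens and two CH2CH2 bridges. Ring A is a methoxy-1,4-benzoquinone (Q1 carbonyl, Q2 methoxy, Q3 CH, Q4 carbonyl, Q5 aryloxy, Q6 alkyl), ring B a para-phenylene, ring C a phenol (C1 aryloxy carbon, C2 CH, C3 bridge carbon, C4 and C5 CH, C6 hydroxyl carbon) and ring D a meta-phenylene. They are joined as Q6–CH2CH2–ring B–O–C1 and C3–CH2CH2–ring D–O–Q5. The molecule has no stereocentre, so nothing has to be set or relayed in space; the difficulties are regiochemistry and ring closure. Ring A needs oxygen on four carbons and carbon on a fifth in a fixed order, and both ether oxygens sit at hindered positions: Q5 lies between the Q4 oxygen and the Q6 side chain, and C1 lies next to the free hydroxyl at C6. The quinone is a doubly vinylogous ester that nucleophiles, bases and reductants attack, in the worst case with loss of the ring D aryloxide at Q5, so it has to be unveiled last from a protected hydroquinone. The free phenol of ring C has to stay distinguishable from the two hydroquinone oxygens of ring A throughout. The enabling feature is ring C itself: a 2-aryloxy-4-alkylphenol is the dehydrogenated form of a 2-aryloxy-4-alkylcyclohex-2-enone. C2 and C3 of that enone can come from an aldehyde and C4, C5, C6 and C1 from an aryloxymethyl vinyl ketone, so the hindered C1–O bond never has to be made on an aromatic ring.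

## Retrosynthesis

**Quinone from protected hydroquinone.** Target 24 is traced back to hydroquinone 23 and from there to the macrocyclic dibenzyl ether 22; only two O–benzyl bonds are cut. Benzyl is preferred to methyl because oxidative demethylation would also attack the ring C phenol and would have to choose between two para-dioxygen pairs on ring A. Hydrogenolysis is neutral, and the electron-rich hydroquinone 23 should oxidise in air. The forward step requires that no aryl halide or alkene is left in 22, which fixes the macrocyclisation before it.

**Macrocycle opened at ring B.** In 22 the bond between the para carbon of ring B and the CH2 of the Q6 bridge is cut, leading through alkylborane 21 to the open-chain iodo styrene 20. Closing the ring at either ether oxygen would place the ring-forming event at a hindered carbon, whereas this sp3–sp2 bond is formed at an unhindered para position. Compound 20 has no large ring and carries only an aryl iodide and a vinyl group as handles. The forward reaction needs a terminal-selective hydroboration and a dilute B-alkyl Suzuki coupling that tolerates the free phenol.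

**Ring C dearomatised.** Phenol 20 is the tautomer of dienone 19, which is the dehydrogenation product of cyclohexenone 18. This turns the 1,2,4-pattern of ring C into a consequence of carbonyl chemistry. The forward step must remove two hydrogens without touching the tetraoxygenated ring A, the styrene, the benzyl ethers or the C–I bond. This argues for a low-temperature enolate dehydrogenation over a hot quinone oxidant.

**Ring C cut into aldehyde and vinyl ketone (key disconnection).** In 18 the C3–C4 and C1–C2 bonds are cut, through aldol 17 and keto aldehyde 16, to aldehyde 11 and vinyl ketone 15. The neighbouring option, arylating a catechol derivative at C1, would need a coupling next to a protected hydroxyl and differentiation of two catechol oxygens. Here the ring B oxygen is already attached to the future C1 before ring C exists. The cut divides the molecule into two halves of similar size, the ring A/ring D aldehyde and the ring B enone. The forward reaction must form both bonds with the right regiochemistry; the stereocentre at C3 does not matter.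

**Vinyl ketone.** Enone 15 is cut at the carbonyl–vinyl bond to Weinreb amide 14, and 14 at the ether C–O bond to 4-iodophenol 12 and 2-chloro-N-methoxy-N-methylacetamide 13. Both steps are routine; the only demand is that the sensitive enone is released under conditions that do not let the liberated amine add to it.

**Aldehyde: ring D attached to ring A.** Aldehyde 11 comes from ester 10 by partial reduction, and 10 is cut at the Q5 oxygen–ring D bond into vinylphenol 7 and bromo ester 9, the methyl ester of acid 8. The reverse polarity, substitution on ring A, is not available on so electron-rich a ring, so 7 must be the nucleophile. The ester is carried through the coupling because a free aldehyde would not survive base and heat. The forward step is an Ullmann ether synthesis with a 2,6-disubstituted phenol.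

**Ring A substitution pattern.** Vinylphenol 7 is traced to salicylaldehyde 6 (Wittig methylenation), and 6 to phenol 5 by cutting the Q6–CHO bond. Only one ortho position of 5 is free, so a phenoxide-directed formylation has no choice of site. Phenol 5 comes from aldehyde 3 through formate 4 (aryl migration in a Baeyer–Villiger oxidation), and 3 from dibenzyl ether 2 by formylation para to the methoxy group. Ether 2 is the dibenzyl ether of 2-methoxyhydroquinone 1. Each step adds one substituent at a position the existing ones dictate.

## Roads not taken

**Alternative 1:** The cut is the ring B oxygen–C1 bond of the macrocycle. In the forward direction Tl(NO3)3 (trivalent thallium) in methanol would oxidise the 2,6-dibromophenol ring C of the open-chain bisphenol A2. The ring B phenol oxygen would add to a bromine-bearing ortho carbon, and zinc in acetic acid would expel bromide to give macrocycle A1. The merit is real: one operation makes the most hindered ether, next to the free hydroxyl, and closes the 18-membered ring at the same time, and A2 is a simple acyclic precursor. The weak points are stoichiometric thallium, the four halogens that must be installed to steer the oxidation, and the three that remain in A1 and must be removed. The electron-rich ring A, even as its diacetate, is also exposed to a strong one-electron oxidant, and such couplings depend heavily on how well the open chain folds. Against the chosen plan, Alternative 1 is more direct at the decisive ether. The chosen plan avoids thallium and halogen bookkeeping and makes the same ether by plain alkylation of 12, at the cost of building ring C over several steps through 18.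

**Alternative 2:** The cut runs through ring A at the Q1–Q2 bond. Heating the macrocyclic 4-ethynyl-4-hydroxycyclobutenone A4 would open the four-membered ring to a vinylketene, whose ketene carbon bonds to the alkyne terminus to give quinone A3. The merits are that the quinone appears in its final oxidation state without hydroquinone protection, and that the crowded Q5 aryloxy/Q6 alkyl pair is set on a small ring. The weak points are specific to this target. A3 lacks the Q2 methoxy group, so a late oxidative methoxylation must distinguish Q2 from Q3 while methoxide can also attack Q5 and expel the ring D aryloxide, opening the macrocycle. In addition, the macrocycle has to be assembled around a labile aryloxycyclobutenone, and the thermolysis must proceed within a constrained ring. If the methoxylation were selective, this endgame would be shorter than the chosen one. The chosen plan carries the Q2 methoxy from compound 1 and exposes the quinone only in the last step.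

**Alternative 3:** The cut is the Q5 oxygen–ring D bond. The ring A phenoxide of fluoronitroarene A6 (K2CO3, dimethylformamide, high dilution) would displace fluoride para to the nitro group and close the ring to A5. The nitro group would then be removed by reduction, diazotisation and reductive loss of nitrogen. Nitro-activated macro-etherification is among the most dependable ring closures for diaryl ether cyclophanes, needs no metal and accepts hindered phenoxides. In the ring-closing step it is probably more reliable than the B-alkyl Suzuki closure of 20 to 22. Its price is an auxiliary group absent from the target and about three steps to erase it, on a substrate whose electron-rich ring A is exposed to nitrous acid. The nitro reduction must also spare three benzyl ethers, and the hindered ring B–ring C ether of A6 still has to be made by an aryl–oxygen coupling next to a protected hydroxyl. The chosen plan sets against this the absence of any auxiliary group and the formation of that ether by alkylation of 12.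

Key step: step 11

Assumption: the free phenol of 20 is taken to consume one equivalent of 9-BBN as an O-borinate that the aqueous base of the coupling hydrolyses; 21 is drawn accordingly.

## Route

Step 1
Reactants: 1 2-methoxyhydroquinone
Product: 2 1,4-bis(benzyloxy)-2-methoxybenzene
Conditions: BnBr, K2CO3, DMF, N2, rt to 60 °C
Reagents that add atoms: benzyl bromide, BrCc1ccccc1
Why: Williamson ether synthesis on both phenolic oxygens; exclusion of air keeps the hydroquinone dianion from oxidising before it is alkylated.

Step 2
Reactants: 2 1,4-bis(benzyloxy)-2-methoxybenzene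
Product: 3 2,5-bis(benzyloxy)-4-methoxybenzaldehyde
Conditions: POCl3, DMF, 0 to 80 °C; aq. NaOAc
Reagents that add atoms: N,N-dimethylformamide, CN(C)C=O; water, O
Why: Vilsmeier–Haack formylation; a 1,2,4-trialkoxybenzene reacts at the position para to one alkoxy group and ortho to another (para to the methoxy group here), the pattern known for this arene class.

Step 3
Reactants: 3 2,5-bis(benzyloxy)-4-methoxybenzaldehyde
Product: 5 2,5-bis(benzyloxy)-4-methoxyphenol, via aryl formate 4 (not isolated)
Conditions: mCPBA, CH2Cl2, 0 °C to rt; then K2CO3, MeOH, rt
Reagents that add atoms: 3-chloroperoxybenzoic acid, OOC(=O)c1cccc(Cl)c1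
Why: Baeyer–Villiger (Dakin-type) oxidation; the electron-rich aryl group migrates in preference to hydrogen to give formate 4, which methanolysis cleaves to the phenol that becomes the Q5 oxygen.

Step 4
Reactants: 5 2,5-bis(benzyloxy)-4-methoxyphenol
Product: 6 3,6-bis(benzyloxy)-2-hydroxy-5-methoxybenzaldehyde
Conditions: MgCl2, Et3N, (CH2O)n, MeCN, reflux
Reagents that add atoms: formaldehyde (as paraformaldehyde), C=O
Why: Magnesium phenoxide-directed ortho-formylation (Casnati–Skattebøl); delivery through the magnesium chelate is strictly ortho, and the only free ortho position is the future Q6, the other ortho and the para position being blocked.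

Step 5
Reactants: 6 3,6-bis(benzyloxy)-2-hydroxy-5-methoxybenzaldehyde
Product: 7 3,6-bis(benzyloxy)-4-methoxy-2-vinylphenol
Conditions: Ph3PCH3Br (2.5 equiv), KOt-Bu (2.4 equiv), THF, 0 °C to rt
Reagents that add atoms: methyltriphenylphosphonium bromide, C[P+](c1ccccc1)(c1ccccc1)c1ccccc1.[Br-]
Why: Wittig methylenation; the first equivalent of ylide is spent on the phenol and the second converts the salicylaldehyde phenoxide into the styrene, a standard way to 2-vinylphenols.

Step 6
Reactants: 8 4-(3-bromophenyl)butanoic acid
Product: 9 methyl 4-(3-bromophenyl)butanoate
Conditions: MeOH, H2SO4 (cat.), reflux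
Reagents that add atoms: methanol, CO
Why: Fischer esterification; the ester protects the acid during the base-mediated coupling and is the precursor of the aldehyde.

Step 7
Reactants: 7 3,6-bis(benzyloxy)-4-methoxy-2-vinylphenol; 9 methyl 4-(3-bromophenyl)butanoate
Product: 10 methyl 4-{3-[3,6-bis(benzyloxy)-4-methoxy-2-vinylphenoxy]phenyl}butanoate
Conditions: CuI (10 mol %), picolinic acid (20 mol %), K3PO4, DMSO, Ar, 90 °C
Reagents that add atoms: none
Why: Ullmann-type diaryl ether synthesis; copper/picolinic acid catalysis is known to couple electron-rich 2,6-disubstituted phenols with aryl bromides, and the ester and the styrene should be inert under argon in anhydrous medium.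

Step 8
Reactants: 10 methyl 4-{3-[3,6-bis(benzyloxy)-4-methoxy-2-vinylphenoxy]phenyl}butanoate
Product: 11 4-{3-[3,6-bis(benzyloxy)-4-methoxy-2-vinylphenoxy]phenyl}butanal
Conditions: i-Bu2AlH (1.1 equiv), CH2Cl2, −78 °C; MeOH, aq. potassium sodium tartrate
Reagents that add atoms: none
Why: Partial reduction of a methyl ester with i-Bu2AlH; at −78 °C the tetrahedral aluminium hemiacetal persists and releases the aldehyde only on work-up, while the styrene and the ethers are not touched.

Step 9
Reactants: 12 4-iodophenol; 13 2-chloro-N-methoxy-N-methylacetamide
Product: 14 2-(4-iodophenoxy)-N-methoxy-N-methylacetamide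
Conditions: K2CO3, KI (cat.), acetone, reflux
Reagents that add atoms: none
Why: Williamson ether synthesis with an activated α-chloro amide; this simple alkylation creates the oxygen–carbon bond that ends as the hindered ring B–O–C1 ether.

Step 10
Reactants: 14 2-(4-iodophenoxy)-N-methoxy-N-methylacetamide
Product: 15 1-(4-iodophenoxy)but-3-en-2-one
Conditions: CH2=CHMgBr (1.3 equiv), THF, −78 to 0 °C; inverse quench into cold 1 M HCl
Reagents that add atoms: vinylmagnesium bromide, C=C[Mg]Br
Why: Weinreb ketone synthesis; the chelated tetrahedral intermediate prevents over-addition, and the acidic inverse quench keeps the liberated N,O-dimethylhydroxylamine protonated so that it cannot add to the enone; the aryl iodide does not exchange with a vinyl Grignard reagent at this temperature.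

Step 11
Reactants: 11 4-{3-[3,6-bis(benzyloxy)-4-methoxy-2-vinylphenoxy]phenyl}butanal; 15 1-(4-iodophenoxy)but-3-en-2-one
Product: 18 racemic 4-(2-{3-[3,6-bis(benzyloxy)-4-methoxy-2-vinylphenoxy]phenyl}ethyl)-2-(4-iodophenoxy)cyclohex-2-en-1-one, via keto aldehyde 16 (not isolated), via cyclic aldol 17 (not isolated)
Conditions: pyrrolidine (0.3 equiv), PhCO2H (0.3 equiv), THF, 0 °C to rt, slow addition of 15 (1.3 equiv); then aq. KOH, n-Bu4NOH (cat.), THF/Et2O, 40 °C
Reagents that add atoms: none
Why: Pyrrolidine condenses with aldehyde 11 to an enamine whose nucleophilic carbon (the future C3) adds to the unsubstituted terminus of vinyl ketone 15, forming the C3–C4 bond; hydrolysis returns the amine and gives keto aldehyde 16. Under hydroxide the ketone of 16 enolises toward the aryloxy-bearing methylene, its more acidic α-position, and this carbon adds to the aldehyde (C1–C2 bond) to give aldol 17, which loses water by an E1cB pathway to the conjugated enone 18. The closest known reaction type is the amine-catalysed Michael addition of α-unbranched aldehydes to vinyl ketones followed by base-mediated aldol condensation to 4-substituted cyclohex-2-enones, together with Robinson annulations of alkoxymethyl vinyl ketones that give 2-alkoxycyclohexenones. The ring closes in a six-membered 6-(enolexo)-exo-trig mode, the enolate carbon attacking the aldehyde carbonyl. The one new stereocentre, C3, is formed without control and 18 is racemic; this is accepted because C3 becomes sp2 in step 12, and the two further centres of 17 disappear on dehydration. The step needs regiocontrol in both bonds: the enamine can only attack the β-terminus of the enone, and the only alternative aldol closures would give four-membered rings, so the aryloxy group must end on C1 next to the carbonyl carbon C6. Self-condensation of 11 is held back by slow addition of the enone and low aldehyde concentration, and the styrene, benzyl ethers and aryl iodide are inert to amine and hydroxide.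

Step 12
Reactants: 18 racemic 4-(2-{3-[3,6-bis(benzyloxy)-4-methoxy-2-vinylphenoxy]phenyl}ethyl)-2-(4-iodophenoxy)cyclohex-2-en-1-one
Product: 20 4-(2-{3-[3,6-bis(benzyloxy)-4-methoxy-2-vinylphenoxy]phenyl}ethyl)-2-(4-iodophenoxy)phenol, via cyclohexadienone 19 (not isolated)
Conditions: LiN(i-Pr)2 (1.2 equiv), THF, −78 °C; PhS(Cl)=N-t-Bu, −78 °C to rt; aq. NH4Cl
Reagents that add atoms: none
Why: Mukaiyama dehydrogenation of a ketone enolate; kinetic deprotonation at C5 gives the cross-conjugated dienolate, which attacks sulfur of N-tert-butylbenzenesulfinimidoyl chloride, and the adduct eliminates at low temperature across C4–C5 to dienone 19, the keto tautomer of phenol 20, which aromatises on work-up. The method is not an oxidant toward the electron-rich ring A, the styrene or the benzyl ethers, and the amide base leaves the C–I bond alone at −78 °C.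

Step 13
Reactants: 20 4-(2-{3-[3,6-bis(benzyloxy)-4-methoxy-2-vinylphenoxy]phenyl}ethyl)-2-(4-iodophenoxy)phenol
Product: 22 macrocyclic dibenzyl ether (18-membered ring of the target with ring A as its Q1,Q4-bis(benzyloxy)-Q2-methoxy arene and ring C as free phenol), via alkylborane 21 (not isolated)
Conditions: 9-BBN (3 equiv), THF, 0 °C to rt; then slow addition to Pd(dppf)Cl2 (10 mol %), AsPh3, Cs2CO3, DMF/THF/H2O, 60 °C, high dilution
Reagents that add atoms: none
Why: Anti-Markovnikov hydroboration of the hindered styrene with 9-BBN places boron on the terminal carbon, and an intramolecular B-alkyl Suzuki–Miyaura coupling follows: zerovalent palladium inserts into the ring B C–I bond, base-assisted transmetalation transfers the primary alkyl group, and reductive elimination closes the 18-membered ring at the unhindered para carbon. The bidentate dppf ligand disfavours β-hydride elimination, and slow addition keeps the open-chain borane dilute.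

Step 14
Reactants: 22 macrocyclic dibenzyl ether
Product: 24 target quinone CNP0332646.0, via hydroquinone 23 (not isolated)
Conditions: H2 (1 atm), Pd/C, EtOAc/MeOH, rt; filter; then air, rt
Reagents that add atoms: none
Why: Hydrogenolysis of the two benzyl ethers releases the electron-rich methoxy/aryloxy hydroquinone 23, which after removal of the catalyst should be autoxidised by air to the quinone; the ring C phenol has no para or ortho hydroxyl partner and should stay unoxidised, and the diaryl ethers are stable to hydrogenolysis.

## Compound list

1 | 2-methoxyhydroquinone (2-methoxybenzene-1,4-diol) | COc1cc(O)ccc1O | starting material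
2 | 1,4-bis(benzyloxy)-2-methoxybenzene | COc1cc(OCc2ccccc2)ccc1OCc1ccccc1 | intermediate
3 | 2,5-bis(benzyloxy)-4-methoxybenzaldehyde | COc1cc(OCc2ccccc2)c(C=O)cc1OCc1ccccc1 | intermediate
4 | 2,5-bis(benzyloxy)-4-methoxyphenyl formate (not isolated) | COc1cc(OCc2ccccc2)c(OC=O)cc1OCc1ccccc1 | intermediate
5 | 2,5-bis(benzyloxy)-4-methoxyphenol | COc1cc(OCc2ccccc2)c(O)cc1OCc1ccccc1 | intermediate
6 | 3,6-bis(benzyloxy)-2-hydroxy-5-methoxybenzaldehyde | COc1cc(OCc2ccccc2)c(O)c(C=O)c1OCc1ccccc1 | intermediate
7 | 3,6-bis(benzyloxy)-4-methoxy-2-vinylphenol | COc1cc(OCc2ccccc2)c(O)c(C=C)c1OCc1ccccc1 | intermediate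
8 | 4-(3-bromophenyl)butanoic acid | OC(=O)CCCc1cccc(Br)c1 | starting material
9 | methyl 4-(3-bromophenyl)butanoate | COC(=O)CCCc1cccc(Br)c1 | intermediate
10 | methyl 4-{3-[3,6-bis(benzyloxy)-4-methoxy-2-vinylphenoxy]phenyl}butanoate | COC(=O)CCCc1cccc(Oc2c(OCc3ccccc3)cc(OC)c(OCc3ccccc3)c2C=C)c1 | intermediate
11 | 4-{3-[3,6-bis(benzyloxy)-4-methoxy-2-vinylphenoxy]phenyl}butanal | O=CCCCc1cccc(Oc2c(OCc3ccccc3)cc(OC)c(OCc3ccccc3)c2C=C)c1 | intermediate
12 | 4-iodophenol | Oc1ccc(I)cc1 | starting material
13 | 2-chloro-N-methoxy-N-methylacetamide | CON(C)C(=O)CCl | starting material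
14 | 2-(4-iodophenoxy)-N-methoxy-N-methylacetamide | CON(C)C(=O)COc1ccc(I)cc1 | intermediate
15 | 1-(4-iodophenoxy)but-3-en-2-one | C=CC(=O)COc1ccc(I)cc1 | intermediate
16 | racemic 2-(2-{3-[3,6-bis(benzyloxy)-4-methoxy-2-vinylphenoxy]phenyl}ethyl)-6-(4-iodophenoxy)-5-oxohexanal (not isolated) | O=CC(CCc1cccc(Oc2c(OCc3ccccc3)cc(OC)c(OCc3ccccc3)c2C=C)c1)CCC(=O)COc1ccc(I)cc1 | intermediate
17 | 4-(2-{3-[3,6-bis(benzyloxy)-4-methoxy-2-vinylphenoxy]phenyl}ethyl)-3-hydroxy-2-(4-iodophenoxy)cyclohexan-1-one, mixture of racemic diastereomers (not isolated) | O=C1CCC(CCc2cccc(Oc3c(OCc4ccccc4)cc(OC)c(OCc4ccccc4)c3C=C)c2)C(O)C1Oc1ccc(I)cc1 | intermediate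
18 | racemic 4-(2-{3-[3,6-bis(benzyloxy)-4-methoxy-2-vinylphenoxy]phenyl}ethyl)-2-(4-iodophenoxy)cyclohex-2-en-1-one | O=C1CCC(CCc2cccc(Oc3c(OCc4ccccc4)cc(OC)c(OCc4ccccc4)c3C=C)c2)C=C1Oc1ccc(I)cc1 | intermediate
19 | racemic 4-(2-{3-[3,6-bis(benzyloxy)-4-methoxy-2-vinylphenoxy]phenyl}ethyl)-2-(4-iodophenoxy)cyclohexa-2,5-dien-1-one (not isolated) | O=C1C=CC(CCc2cccc(Oc3c(OCc4ccccc4)cc(OC)c(OCc4ccccc4)c3C=C)c2)C=C1Oc1ccc(I)cc1 | intermediate
20 | 4-(2-{3-[3,6-bis(benzyloxy)-4-methoxy-2-vinylphenoxy]phenyl}ethyl)-2-(4-iodophenoxy)phenol | Oc1ccc(CCc2cccc(Oc3c(OCc4ccccc4)cc(OC)c(OCc4ccccc4)c3C=C)c2)cc1Oc1ccc(I)cc1 | intermediate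
21 | B-alkyl-9-BBN borane of 20: boron on the terminal carbon of the former vinyl group, ring C oxygen as its 9-borabicyclo[3.3.1]nonan-9-yl borinate (not isolated) | COc1cc(OCc2ccccc2)c(Oc2cccc(CCc3ccc(OB4C5CCCC4CCC5)c(Oc4ccc(I)cc4)c3)c2)c(CCB2C3CCCC2CCC3)c1OCc1ccccc1 | intermediate
22 | macrocyclic dibenzyl ether: 18-membered ring of the target, ring A as Q1,Q4-bis(benzyloxy)-Q2-methoxy arene, ring C free phenol | COc1cc(OCc4ccccc4)c2c(CCc3ccc(cc3)Oc3cc(ccc3O)CCc3cccc(c3)O2)c1OCc1ccccc1 | intermediate
23 | macrocyclic hydroquinone: 22 without its two benzyl groups (not isolated) | COc1cc(O)c2c(CCc3ccc(cc3)Oc3cc(ccc3O)CCc3cccc(c3)O2)c1O | intermediate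
24 | target CNP0332646.0: macrocyclic 2-methoxy-5-aryloxy-6-alkyl-1,4-benzoquinone with free ring C phenol | COC1=CC(=O)C2=C(CCc3ccc(cc3)Oc3cc(ccc3O)CCc3cccc(c3)O2)C1=O | target

## Step count and risk

Total: 14 steps. Longest linear sequence: 11 steps from 1 (steps 1, 2, 3, 4, 5, 7, 8, 11, 12, 13, 14). The ring D branch (step 6) and the ring B branch (steps 9 and 10) join it at steps 7 and 11.

**Step 11 (key step).** The most likely failure is that oligomerisation of the aryloxymethyl vinyl ketone, or self-aldolisation of the aldehyde, outruns the cross Michael addition; less likely, the aldol stops before dehydration. The fallback forms the same C3–C4 bond by alkylation instead of conjugate addition. It sets out from 11 and 15 and returns to the route at 18.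
- Aldehyde 11 is condensed with cyclohexylamine to the N-cyclohexyl imine F1.
- Enone 15 is converted with NaI and Me3SiCl in MeCN, then ethylene glycol, into the β-iodo ketal 2-(2-iodoethyl)-2-[(4-iodophenoxy)methyl]-1,3-dioxolane F2.
- Deprotonation of F1 with LiN(i-Pr)2 and alkylation of the metalloenamine with F2 gives the alkylated imine F3.
- A buffered aqueous acetic acid work-up hydrolyses F3 to the aldehyde ketal F4.
- Aqueous HCl in THF unmasks the ketone to give 16, now isolated, and KOH closes it to 18 as in the second stage of step 11.

**Step 13.** Intermolecular coupling to oligomers, or protodeboronation and β-hydride elimination, may win over closure of the strained cyclophane. The fallback closes the same bridge by olefin metathesis. It sets out from 20 and returns at 24.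
- Suzuki vinylation of the aryl iodide (potassium vinyltrifluoroborate, Pd(dppf)Cl2, Cs2CO3, THF/H2O) gives the divinyl phenol F5.
- Ring-closing metathesis at high dilution with the second-generation Hoveyda–Grubbs catalyst RuCl2(H2IMes)(=CH-C6H4-2-O-i-Pr) gives the macrocyclic stilbene F6; its alkene geometry is left undefined.
- Under the conditions of step 14 the alkene is hydrogenated as the benzyl ethers are cleaved, giving 23 and, in air, 24.

**Step 12.** Deprotonation may occur at C3 instead of C5 and give the extended dienolate, which cannot eliminate after sulfur transfer; the phenoxide formed may also be sulfenylated. The fallback does not depend on the site of enolisation. It sets out from 18 and returns at 20.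
- Me3SiOTf and Et3N in CH2Cl2 convert 18 into the trimethylsilyl dienol ether F7; either regioisomer is a cyclohexa-1,3-diene.
- DDQ at 0 °C removes hydride from that diene and gives the aryl silyl ether F8.
- K2CO3 in MeOH cleaves F8 to 20.
Exposure of ring A to DDQ is brief and cold in this variant.

**Step 7.** Carbon–oxygen bond formation at the doubly ortho-substituted phenoxide may be slow, so that thermal polymerisation of the vinylphenol or saponification of the ester takes over at 90 °C. The fallback is an oxidative coupling at room temperature. It sets out from 9 and 7 and returns at 10.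
- Palladium-catalysed borylation of 9 (B2(OH)4, Pd(OAc)2/XPhos, KOAc, EtOH) gives [3-(4-methoxy-4-oxobutyl)phenyl]boronic acid F9.
- Chan–Lam coupling of F9 with 7 (Cu(OAc)2, pyridine, 4 Å molecular sieves, CH2Cl2, air, rt) gives 10; 2,6-disubstituted phenols are known partners in this reaction.

**Step 4.** Formylation at the only free ortho position, which is flanked by a benzyloxy group, may be sluggish, and the hydroxymethyl intermediate may condense with a second phenol instead of being oxidised. The fallback introduces the vinyl group by halogenation and cross-coupling. It sets out from 5 and returns at 7, bypassing 6 and step 5.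
- N-Bromosuccinimide in CH2Cl2 at low temperature brominates ortho to the hydroxyl (the para position is blocked) and gives 3,6-bis(benzyloxy)-2-bromo-4-methoxyphenol F10.
- Suzuki–Miyaura vinylation (potassium vinyltrifluoroborate, Pd(OAc)2/SPhos, K2CO3, THF/H2O) gives 7.

## Further compounds

F1 | step 11 | N-cyclohexyl imine of 11, (E)-N-cyclohexyl-4-{3-[3,6-bis(benzyloxy)-4-methoxy-2-vinylphenoxy]phenyl}butan-1-imine | C1CCCCC1/N=C/CCCc1cccc(Oc2c(OCc3ccccc3)cc(OC)c(OCc3ccccc3)c2C=C)c1
F2 | step 11 | 2-(2-iodoethyl)-2-[(4-iodophenoxy)methyl]-1,3-dioxolane | ICCC1(COc2ccc(I)cc2)OCCO1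
F3 | step 11 | racemic alkylated imine, N-cyclohexyl imine of F4 | C1CCCCC1/N=C/C(CCc1cccc(Oc2c(OCc3ccccc3)cc(OC)c(OCc3ccccc3)c2C=C)c1)CCC1(COc2ccc(I)cc2)OCCO1
F4 | step 11 | racemic aldehyde ketal, ethylene ketal of keto aldehyde 16 | O=CC(CCc1cccc(Oc2c(OCc3ccccc3)cc(OC)c(OCc3ccccc3)c2C=C)c1)CCC1(COc2ccc(I)cc2)OCCO1
F5 | step 13 | divinyl phenol, 4-(2-{3-[3,6-bis(benzyloxy)-4-methoxy-2-vinylphenoxy]phenyl}ethyl)-2-(4-vinylphenoxy)phenol | Oc1ccc(CCc2cccc(Oc3c(OCc4ccccc4)cc(OC)c(OCc4ccccc4)c3C=C)c2)cc1Oc1ccc(C=C)cc1
F6 | step 13 | macrocyclic stilbene, 22 with CH=CH in place of the Q6–ring B CH2CH2 bridge, alkene geometry undefined | COc1cc(OCc4ccccc4)c2c(C=Cc3ccc(cc3)Oc3cc(ccc3O)CCc3cccc(c3)O2)c1OCc1ccccc1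
F7 | step 12 | racemic trimethylsilyl dienol ether of 18 (2-silyloxy-1,3-diene isomer drawn) | C[Si](C)(C)OC1=CCC(CCc2cccc(Oc3c(OCc4ccccc4)cc(OC)c(OCc4ccccc4)c3C=C)c2)C=C1Oc1ccc(I)cc1
F8 | step 12 | trimethylsilyl ether of phenol 20 | C[Si](C)(C)Oc1ccc(CCc2cccc(Oc3c(OCc4ccccc4)cc(OC)c(OCc4ccccc4)c3C=C)c2)cc1Oc1ccc(I)cc1
F9 | step 7 | [3-(4-methoxy-4-oxobutyl)phenyl]boronic acid | COC(=O)CCCc1cccc(B(O)O)c1
F10 | step 4 | 3,6-bis(benzyloxy)-2-bromo-4-methoxyphenol | COc1cc(OCc2ccccc2)c(O)c(Br)c1OCc1ccccc1
A1 | alternative 1 | macrocyclic diaryl ether with free ring C phenol, one bromine on ring C, two chlorines on ring B, ring A diacetate | COc1cc(OC(C)=O)c2c(CCc3cc(Cl)c(c(Cl)c3)Oc3cc(cc(Br)c3O)CCc3cccc(c3)O2)c1OC(C)=O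
A2 | alternative 1 | open-chain bisphenol: ring C as 2,6-dibromophenol, ring B as 2,6-dichlorophenol, ring A diacetate | COc1cc(OC(C)=O)c(Oc2cccc(CCc3cc(Br)c(O)c(Br)c3)c2)c(CCc2cc(Cl)c(O)c(Cl)c2)c1OC(C)=O
A3 | alternative 2 | macrocyclic 2-aryloxy-3-alkyl-1,4-benzoquinone lacking the Q2 methoxy, ring C as methoxymethyl ether | O=C1C=CC(=O)C2=C1CCc1ccc(cc1)Oc1cc(ccc1OCOC)CCc1cccc(c1)O2
A4 | alternative 2 | racemic macrocyclic 4-ethynyl-4-hydroxycyclobutenone (2-alkyl, 3-aryloxy), ring C as methoxymethyl ether | O=C1C(CCc2ccc(cc2)Oc2cc(ccc2OCOC)CCc2cccc(c2)O3)=C3C1(O)C#C
A5 | alternative 3 | tribenzyl-protected macrocycle with a nitro group on ring D para to the new ether oxygen | COc1cc(OCc2ccccc2)c2c(CCc3ccc(cc3)Oc3cc(ccc3OCc3ccccc3)CCc3cc(ccc3[N+](=O)[O-])O2)c1OCc1ccccc1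
A6 | alternative 3 | open-chain Q5 phenol carrying a 5-fluoro-2-nitrophenyl ring D, rings A and C benzyl-protected | COc1cc(OCc2ccccc2)c(O)c(CCc2ccc(cc2)Oc2cc(ccc2OCc2ccccc2)CCc2cc(F)ccc2[N+](=O)[O-])c1OCc1ccccc1
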